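**Plan**
1. Retrosynthesis: remove the MOM helper from O7, take the 1,2-diketone back to a deoxybenzoin (benzylic C=O from CH2), cut the CH2–aryl bond to ring B (ketone α-arylation) and the O5–CH3 bond, then open the pyran ring at O1–C2 and C4–C4a to an aryl 1,1-dimethylpropargyl ether of phloroacetophenone.
2. Forward: ring A is bought as phloroacetophenone; its 4-OH is propargylated, one ortho OH is capped as a MOM ether, and the pyran ring forms in one thermal cascade (step 3). O-methylation, α-arylation with the prenyloxyphenyl bromide (ring B), aerobic oxidation to the diketone and MOM removal finish the route.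
3. Enabling feature: in ring A the oxygen on C8a and the chain C4a–C4=C3–C2(CH3)2 ortho to it form, in the ortho-quinone methide tautomer, a 1-oxatriene (O=C8a–C4a=C4–C3=C2). Its 6π closure makes O1–C2 and re-aromatises ring A; the hydrogen bond between the acetyl C=O on C6 and the hydroxyl on C5 decides which ortho carbon carries the chain.
4. Stereochemistry: the target has no stereocentre; the C3=C4 alkene is cis by ring constraint, and the transient stereocentres of 5 and 14 vanish within their own steps.

Key step: step 3

Assumption: commercial phloroacetophenone monohydrate is dried before use, and the target is taken as the open 2-hydroxybenzil shown by its SMILES. Ring carbons of 3 and 4 are numbered from the acetyl-bearing carbon (C1); chromenes carry the usual O1–C8a numbering.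

**Step 1**
Reactants: 1 phloroacetophenone (1-(2,4,6-trihydroxyphenyl)ethanone); 2 propargylic chloride (3-chloro-3-methylbut-1-yne)
Product: 3 propargyl ether diol (1-[2,6-dihydroxy-4-(2-methylbut-3-yn-2-yloxy)phenyl]ethanone)
Conditions: DBU (1.05 equiv), CuCl2·2H2O (1 mol %), MeCN, 0 °C
Reagents that add atoms: none
Why: Copper-catalysed propargylic etherification of a phenol (through a copper allenylidene) should take place at the para hydroxyl, the most acidic and least hindered one, when only one equivalent of base is used.

**Step 2**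
Reactants: 3 propargyl ether diol
Product: 4 mono-MOM ether (1-[2-hydroxy-6-(methoxymethoxy)-4-(2-methylbut-3-yn-2-yloxy)phenyl]ethanone)
Conditions: MOMCl (1.1 equiv), i-Pr2NEt, CH2Cl2, 0 °C
Reagents that add atoms: chloromethyl methyl ether (MOMCl), COCCl
Why: Acetal protection (O-alkylation) of one of two equivalent ortho hydroxyls should stop after the first, because the remaining hydroxyl is then held in the hydrogen bond to the ketone.

**Step 3**
Reactants: 4 mono-MOM ether
Product: 8 chromene phenol (1-[5-hydroxy-7-(methoxymethoxy)-2,2-dimethyl-2H-chromen-6-yl]ethanone), via allenyl cyclohexadienone 5 (not isolated), via ortho-allenylphenol 6 (not isolated), via ortho-quinone methide 7 (not isolated)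
Conditions: o-xylene (degassed), 140 °C
Reagents that add atoms: none
Why: Heating should trigger an aryl propargyl ether Claisen [3,3] shift onto C3 (between the free OH and the ether oxygen) to give dienone 5, which tautomerises to allenylphenol 6; a [1,5]-hydrogen shift from the new O–H to the central allene carbon gives the (Z)-1-oxatriene 7, and a thermal disrotatory oxa-6π electrocyclisation joins the phenolic oxygen to the C(CH3)2 carbon. The closest known reaction type is the thermal rearrangement of aryl 1,1-dimethylpropargyl ethers to 2,2-dimethyl-2H-chromenes. The pyran ring closes as a six-membered ring by 6π electrocyclisation of the ortho-quinone methide (O–C bond formation at the diene terminus), driven by re-aromatisation of ring A. No stereocentre survives: the sp3 carbon of 5 is lost on tautomerisation, the product is achiral and its ring alkene is necessarily cis. The step needs site selectivity between the ortho carbons C3 and C5: the hydrogen bond of the free 2-OH to the acetyl C=O fixes double-bond character in C1=C2 and C3=C4, so the shift should go to C3 and 5 keeps its chelated enol–ketone unit, whereas C5 sits next to the bulkier, non-chelating MOM ether. The chelated 2-OH stays locked to the ketone, so only the oxygen that carried the propargyl group should take part in the hydrogen shift and the ring closure.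

**Step 4**
Reactants: 8 chromene phenol
Product: 9 methyl ether (1-[5-methoxy-7-(methoxymethoxy)-2,2-dimethyl-2H-chromen-6-yl]ethanone)
Conditions: MeI, K2CO3, DMF, 40 °C
Reagents that add atoms: iodomethane (MeI), CI
Why: Williamson O-methylation of the only free hydroxyl; the chelated, hindered phenol should react in a polar aprotic solvent with gentle warming, and the MOM ether is inert to base.

**Step 5**
Reactants: 10 4-bromophenol; 11 prenyl bromide (1-bromo-3-methylbut-2-ene)
Product: 12 aryl bromide (1-bromo-4-[(3-methylbut-2-en-1-yl)oxy]benzene)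
Conditions: K2CO3, acetone, reflux
Reagents that add atoms: none
Why: Williamson ether synthesis by SN2 displacement at the primary allylic bromide by the phenoxide.

**Step 6**
Reactants: 9 methyl ether; 12 aryl bromide
Product: 13 deoxybenzoin (1-[5-methoxy-7-(methoxymethoxy)-2,2-dimethyl-2H-chromen-6-yl]-2-{4-[(3-methylbut-2-en-1-yl)oxy]phenyl}ethanone)
Conditions: Pd2(dba)3 (1 mol %), XPhos (2.5 mol %), NaOtBu (2.2 equiv), toluene, 80 °C
Reagents that add atoms: none
Why: Palladium-catalysed α-arylation of a methyl ketone enolate with an aryl bromide (Buchwald–Hartwig type) at the single enolisable site; the bulky biarylphosphine should favour mono-arylation and fast oxidative addition of the C–Br bond over ionisation of the prenyl ether at zerovalent palladium.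

**Step 7**
Reactants: 13 deoxybenzoin
Product: 15 MOM-protected benzil (1-[5-methoxy-7-(methoxymethoxy)-2,2-dimethyl-2H-chromen-6-yl]-2-{4-[(3-methylbut-2-en-1-yl)oxy]phenyl}ethane-1,2-dione), via alpha-hydroperoxy ketone 14 (not isolated)
Conditions: O2 (1 atm), DABCO (0.2 equiv), DMF, 90 °C
Reagents that add atoms: dioxygen, O=O
Why: Base-catalysed aerobic oxidation (enolate autoxidation) of the doubly activated methylene should give hydroperoxide 14, which loses water (Kornblum–DeLaMare-type elimination) to the 1,2-diketone; the non-electrophilic oxidant should leave both alkenes alone.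

**Step 8**
Reactants: 15 MOM-protected benzil
Product: 16 ficucaricone C (1-(7-hydroxy-5-methoxy-2,2-dimethyl-2H-chromen-6-yl)-2-{4-[(3-methylbut-2-en-1-yl)oxy]phenyl}ethane-1,2-dione)
Conditions: HCl (cat.) in MeOH, THF, 40 °C
Reagents that add atoms: none
Why: Acid-catalysed transacetalisation to methanol; a MOM ether ortho to a ketone is cleaved under mild conditions that the aryl prenyl ether and the chromene should survive, and the freed hydroxyl is stabilised by the hydrogen bond to the ketone.

**Compound list**
1 | 1-(2,4,6-trihydroxyphenyl)ethanone (phloroacetophenone) | CC(=O)c1c(O)cc(O)cc1O | starting material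
2 | 3-chloro-3-methylbut-1-yne | CC(C)(Cl)C#C | starting material
3 | 1-[2,6-dihydroxy-4-(2-methylbut-3-yn-2-yloxy)phenyl]ethanone | CC(=O)c1c(O)cc(OC(C)(C)C#C)cc1O | intermediate
4 | 1-[2-hydroxy-6-(methoxymethoxy)-4-(2-methylbut-3-yn-2-yloxy)phenyl]ethanone | CC(=O)c1c(O)cc(OC(C)(C)C#C)cc1OCOC | intermediate
5 | 4-acetyl-5-hydroxy-3-(methoxymethoxy)-6-(3-methylbuta-1,2-dien-1-yl)cyclohexa-2,4-dien-1-one (racemic) | CC(=O)C1=C(O)C(C=C=C(C)C)C(=O)C=C1OCOC | intermediate (not isolated)
6 | 1-[2,4-dihydroxy-6-(methoxymethoxy)-3-(3-methylbuta-1,2-dien-1-yl)phenyl]ethanone | CC(=O)c1c(O)c(C=C=C(C)C)c(O)cc1OCOC | intermediate (not isolated)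
7 | (6Z)-4-acetyl-5-hydroxy-3-(methoxymethoxy)-6-(3-methylbut-2-en-1-ylidene)cyclohexa-2,4-dien-1-one | CC(=O)C1=C(O)/C(=C/C=C(C)C)C(=O)C=C1OCOC | intermediate (not isolated)
8 | 1-[5-hydroxy-7-(methoxymethoxy)-2,2-dimethyl-2H-chromen-6-yl]ethanone | CC(=O)c1c(O)c2C=CC(C)(C)Oc2cc1OCOC | intermediate
9 | 1-[5-methoxy-7-(methoxymethoxy)-2,2-dimethyl-2H-chromen-6-yl]ethanone | CC(=O)c1c(OC)c2C=CC(C)(C)Oc2cc1OCOC | intermediate
10 | 4-bromophenol | Oc1ccc(Br)cc1 | starting material
11 | 1-bromo-3-methylbut-2-ene (prenyl bromide) | CC(C)=CCBr | starting material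
12 | 1-bromo-4-[(3-methylbut-2-en-1-yl)oxy]benzene | CC(C)=CCOc1ccc(Br)cc1 | intermediate
13 | 1-[5-methoxy-7-(methoxymethoxy)-2,2-dimethyl-2H-chromen-6-yl]-2-{4-[(3-methylbut-2-en-1-yl)oxy]phenyl}ethanone | COCOc1cc2OC(C)(C)C=Cc2c(OC)c1C(=O)Cc1ccc(OCC=C(C)C)cc1 | intermediate
14 | 2-hydroperoxy-1-[5-methoxy-7-(methoxymethoxy)-2,2-dimethyl-2H-chromen-6-yl]-2-{4-[(3-methylbut-2-en-1-yl)oxy]phenyl}ethanone (racemic) | COCOc1cc2OC(C)(C)C=Cc2c(OC)c1C(=O)C(OO)c1ccc(OCC=C(C)C)cc1 | intermediate (not isolated)
15 | 1-[5-methoxy-7-(methoxymethoxy)-2,2-dimethyl-2H-chromen-6-yl]-2-{4-[(3-methylbut-2-en-1-yl)oxy]phenyl}ethane-1,2-dione | COCOc1cc2OC(C)(C)C=Cc2c(OC)c1C(=O)C(=O)c1ccc(OCC=C(C)C)cc1 | intermediate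
16 | ficucaricone C, 1-(7-hydroxy-5-methoxy-2,2-dimethyl-2H-chromen-6-yl)-2-{4-[(3-methylbut-2-en-1-yl)oxy]phenyl}ethane-1,2-dione | COc1c2c(cc(O)c1C(=O)C(=O)c1ccc(OCC=C(C)C)cc1)OC(C)(C)C=C2 | target

**Totals**
Total step count: 8. Longest linear sequence: 7 steps (1, 2, 3, 4, 6, 7, 8); step 5 makes the ring B fragment.

**Steps most likely to fail**

Step 3. The sigmatropic shift may lose site selectivity, with part of the material rearranging to the ortho carbon next to the MOM ether; this would end in the isomeric O5/O7 substitution pattern. The fallback removes the choice by symmetry and sets out from 3. Both ortho hydroxyls are capped (MOMCl, NaH, DMF) to give 1-[2,6-bis(methoxymethoxy)-4-(2-methylbut-3-yn-2-yloxy)phenyl]ethanone F1, in which the two ortho carbons are equivalent and only the ether oxygen can close. Heating as in step 3 should give the single chromene 1-[5,7-bis(methoxymethoxy)-2,2-dimethyl-2H-chromen-6-yl]ethanone F2. Acidic methanolysis of both MOM groups gives 1-(5,7-dihydroxy-2,2-dimethyl-2H-chromen-6-yl)ethanone F3. One equivalent of MOMCl with i-Pr2NEt at low temperature should then cap the less hindered 7-OH, since the 5-OH, buttressed by the ring alkene, keeps the hydrogen bond to the ketone. The route is rejoined at 8.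

Step 7. Over-oxidation is the main danger: the hydroperoxide may fragment with C–C cleavage to an acid and an aldehyde, or radical autoxidation may start at the allylic positions. The fallback replaces direct oxygenation by nitrosation and sets out from 13. tert-Butyl nitrite and KOtBu (THF, 0 °C) should give 2-(hydroxyimino)-1-[5-methoxy-7-(methoxymethoxy)-2,2-dimethyl-2H-chromen-6-yl]-2-{4-[(3-methylbut-2-en-1-yl)oxy]phenyl}ethanone F4. Transoximation with buffered aqueous glyoxylic acid in THF at room temperature should free the diketone, and the route is rejoined at 15.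

Step 6. The catalytic cycle may be diverted by ionisation of the aryl prenyl ether at zerovalent palladium (loss or transfer of the prenyl group), by Heck-type insertion of the chromene alkene, or by a second arylation. The fallback builds the two-carbon bridge by polar chemistry, sets out from 9 and replaces steps 6 and 7. Riley oxidation (SeO2, dioxane/H2O, 90 °C) should give 2-[5-methoxy-7-(methoxymethoxy)-2,2-dimethyl-2H-chromen-6-yl]-2-oxoacetaldehyde F5. Bromide 12 is converted with Mg turnings in THF into bromo{4-[(3-methylbut-2-en-1-yl)oxy]phenyl}magnesium F6, which should add at −78 °C to the aldehyde carbon of F5, the ketone being shielded by its two ortho substituents. This gives 2-hydroxy-1-[5-methoxy-7-(methoxymethoxy)-2,2-dimethyl-2H-chromen-6-yl]-2-{4-[(3-methylbut-2-en-1-yl)oxy]phenyl}ethanone F7. MnO2 (CH2Cl2, room temperature) oxidises the benzylic alcohol, and the route is rejoined at 15.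

**Further compounds**
F1 | step 3 | 1-[2,6-bis(methoxymethoxy)-4-(2-methylbut-3-yn-2-yloxy)phenyl]ethanone | CC(=O)c1c(OCOC)cc(OC(C)(C)C#C)cc1OCOC
F2 | step 3 | 1-[5,7-bis(methoxymethoxy)-2,2-dimethyl-2H-chromen-6-yl]ethanone | CC(=O)c1c(OCOC)cc2OC(C)(C)C=Cc2c1OCOC
F3 | step 3 | 1-(5,7-dihydroxy-2,2-dimethyl-2H-chromen-6-yl)ethanone | CC(=O)c1c(O)cc2OC(C)(C)C=Cc2c1O
F4 | step 7 | 2-(hydroxyimino)-1-[5-methoxy-7-(methoxymethoxy)-2,2-dimethyl-2H-chromen-6-yl]-2-{4-[(3-methylbut-2-en-1-yl)oxy]phenyl}ethanone (oxime E/Z mixture) | COCOc1cc2OC(C)(C)C=Cc2c(OC)c1C(=O)C(=NO)c1ccc(OCC=C(C)C)cc1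
F5 | step 6 | 2-[5-methoxy-7-(methoxymethoxy)-2,2-dimethyl-2H-chromen-6-yl]-2-oxoacetaldehyde | COCOc1cc2OC(C)(C)C=Cc2c(OC)c1C(=O)C=O
F6 | step 6 | bromo{4-[(3-methylbut-2-en-1-yl)oxy]phenyl}magnesium | CC(C)=CCOc1ccc([Mg]Br)cc1
F7 | step 6 | 2-hydroxy-1-[5-methoxy-7-(methoxymethoxy)-2,2-dimethyl-2H-chromen-6-yl]-2-{4-[(3-methylbut-2-en-1-yl)oxy]phenyl}ethanone (racemic) | COCOc1cc2OC(C)(C)C=Cc2c(OC)c1C(=O)C(O)c1ccc(OCC=C(C)C)cc1
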